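**Plan**

1. Retrosynthesis (trinervitane numbering; ring A = cyclohexene C1–C2–C3–C4–C16–C15, ring B = cyclopentane C4–C5–C6–C7–C16, ring C = the eleven-membered ring): the acetates are removed, ring C is cut at C8–C9, the side chain at C1–C14, and ring A at C1–C15 and C2–C3.
2. What is left is ring B with C3 (on C4), C15 (on C16) and C8 (on C7) all cis, C3 and C8 being 1,3-related; joining C3 to C8 by a C=C bond that the target does not contain turns ring B into a bicyclo[2.2.1]heptene, which is cut at C4–C5 and C6–C7 into a 5-substituted 2-silyloxycyclopentadiene and an ethylene equivalent.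
3. Forward order: Diels–Alder reaction (ring B plus the temporary ring C3–C4–C5–C6–C7–C8), ozonolysis of the temporary C3=C8 bond, ring A by acyl-anion addition and enol-ether aldol closure, C1–C14 by CrCl2/NiCl2 coupling, ring C by CrCl2/NiCl2 macrocyclisation, selective triacetylation.
4. Stereochemistry: C16 from (R)-4-silyloxycyclopentenone; C4 and C7 from anti-facial cycloaddition; C3 by 1,2-induction from C4; C2 by hydroxyl-directed reduction; C12 from (S)-citronellal; C14 by allylic strain in the coupling; C9 by macrocyclic control.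

Key step: step 3

Remark: the phenylsulfonyl group of the dienophile is a traceless activator (ethylene equivalent), so its regio- and endo/exo orientation in 9 is immaterial and only the expected major isomer is drawn.

**Step 1**
Reactants: 1 (R)-4-(tert-butyldimethylsilyloxy)cyclopent-2-en-1-one; 2 isopropenylmagnesium bromide
Product: 4 (R)-4-(prop-1-en-2-yl)cyclopent-2-en-1-one, via trans-silyloxy ketone 3 (not isolated)
Conditions: CuBr·SMe2 (10 mol%), THF, −78 °C; aq NH4Cl; then DBU, CH2Cl2, 0 °C
Reagents that add atoms: none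
Why: Copper-catalysed conjugate addition of the Grignard reagent should occur anti to the silyloxy group and E1cB loss of silanolate (conjugate addition–β-elimination) then transposes the enone, so the stereocentre of 1 is relayed to the future C16.

**Step 2**
Reactants: 4 (R)-4-(prop-1-en-2-yl)cyclopent-2-en-1-one
Product: 6 (S)-3-methyl-4-(prop-1-en-2-yl)cyclopent-2-en-1-one, via silyl enol ether 5 (not isolated)
Conditions: MeMgBr, CuBr·SMe2 (10 mol%), Me3SiCl, THF, −78 °C; then Pd(OAc)2 (1.05 equiv), MeCN, 23 °C
Reagents that add atoms: methylmagnesium bromide, C[Mg]Br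
Why: Silyl-trapped copper-catalysed conjugate addition followed by Saegusa–Ito oxidation of the regiodefined silyl enol ether should put the methyl group on the β-carbon of a regenerated enone, and the only stereocentre (C16) is not touched.

**Step 3**
Reactants: 6 (S)-3-methyl-4-(prop-1-en-2-yl)cyclopent-2-en-1-one; 7 phenyl vinyl sulfone
Product: 9 2-(tert-butyldimethylsilyloxy)-4-methyl-5-endo-(phenylsulfonyl)-7-(prop-1-en-2-yl)bicyclo[2.2.1]hept-2-ene (isopropenyl syn to C2=C3), via silyloxy diene 8 (not isolated)
Conditions: LiN(iPr)2, THF, −78 °C; TBSOTf, −78 °C; cold pentane–aq NaHCO3 wash; then 7 (3 equiv), CH2Cl2, 0 °C, dark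
Reagents that add atoms: tert-butyldimethylsilyl triflate, CC(C)(C)[Si](C)(C)OS(=O)(=O)C(F)(F)F
Why: Kinetic α'-deprotonation (future C7) and O-silylation give the 2-silyloxycyclopentadiene 8, whose termini C7 and C4 add suprafacially to the vinyl sulfone in a concerted, asynchronous, normal-demand Diels–Alder reaction that forms C7–C6 and C4–C5 together. The closest known reaction type is the cycloaddition of 5-substituted and of 2-silyloxy cyclopentadienes with phenyl vinyl sulfone used as an ethylene equivalent. Ring B (C4–C5–C6–C7–C16) and the temporary six-membered ring (C3–C4–C5–C6–C7–C8) both close by this [4+2] cycloaddition across the cyclic diene, giving the bicyclo[2.2.1]heptene. The dienophile should attack the diene face anti to the C16 isopropenyl group, so the chiral-pool stereocentre C16 fixes C7 and the quaternary C4 and leaves C15 syn to the C3=C8 bridge, which is the all-cis arrangement of C3, C15 and C8 on ring B. The step needs π-facial selectivity (secured by the sp3 C16 substituent on one face) and a cycloaddition faster than the [1,5]-hydrogen shift of the 5-substituted diene (secured by the electron-rich silyloxy diene, excess dienophile and 0 °C). Regio- and endo/exo selectivity do not matter because the sulfonyl-bearing carbon becomes CH2.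

**Step 4**
Reactants: 9 Diels–Alder sulfone
Product: 10 (1R,4S,7S)-2-(tert-butyldimethylsilyloxy)-4-methyl-7-(prop-1-en-2-yl)bicyclo[2.2.1]hept-2-ene
Conditions: Na/Hg (6% Na), Na2HPO4, MeOH–THF, −20 °C
Reagents that add atoms: none
Why: Reductive desulfonylation with buffered sodium amalgam should cleave the C–S bond without touching the silyl enol ether or the isopropenyl group, completing the use of phenyl vinyl sulfone as an ethylene equivalent.

**Step 5**
Reactants: 10 bicyclic silyl enol ether
Product: 12 methyl (1R,2R,3S)-2-acetyl-3-formyl-3-methylcyclopentane-1-carboxylate, via keto aldehyde acid 11 (not isolated)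
Conditions: O3, CH2Cl2–MeOH, −78 °C; Me2S, −78 → 23 °C; then Me3SiCHN2, PhMe–MeOH, 0 °C
Reagents that add atoms: ozone, [O-][O+]=O; (trimethylsilyl)diazomethane, C[Si](C)(C)C=[N+]=[N-]
Why: Ozonolysis should cleave the silyl enol ether (the temporary C3=C8 bond) to the C8 acid and C3 aldehyde and the isopropenyl group to the C15 methyl ketone in one operation, and esterification protects the acid; no stereocentre is touched, so the three carbonyl groups stay cis on ring B.

**Step 6**
Reactants: 12 keto aldehyde ester; 13 ethyl vinyl ether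
Product: 14 methyl (1R,2R,3S)-2-acetyl-3-[(1R)-2-ethoxy-1-(trimethylsilyloxy)prop-2-en-1-yl]-3-methylcyclopentane-1-carboxylate
Conditions: 13, t-BuLi, THF, −78 → 0 °C; then 12, THF, −78 °C; Me3SiCl, −78 → 0 °C
Reagents that add atoms: chlorotrimethylsilane, C[Si](C)(C)Cl
Why: 1-Ethoxyvinyllithium (an acyl anion equivalent) should add to the aldehyde in preference to the ketone and ester at −78 °C, Felkin–Anh attack anti to C16 (the bulkiest substituent on the quaternary C4) sets the C3 carbinol, and silylation in the flask prevents lactonisation onto the cis C8 ester.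

**Step 7**
Reactants: 14 enol ether
Product: 16 methyl (3R,3aS,7R,7aS)-7-hydroxy-4,7a-dimethyl-6-oxo-2,3,3a,6,7,7a-hexahydro-1H-indene-3-carboxylate, via tertiary aldol 15 (not isolated)
Conditions: TiCl4, CH2Cl2, −78 → −20 °C; then 1 M HCl, THF, 23 °C
Reagents that add atoms: water, O
Why: The enol ether is nucleophilic only at C1, so a Lewis-acid-promoted Mukaiyama-type aldol addition to the C15 ketone (6-enolendo-exo-trig) should close ring A with the right regiochemistry, and acid hydrolysis and dehydration give the conjugated enone with the cis ring fusion already fixed by C4 and C16.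

**Step 8**
Reactants: 16 hydroxy enone
Product: 17 methyl 7-hydroxy-5-iodo-4,7a-dimethyl-6-oxo-2,3,3a,6,7,7a-hexahydro-1H-indene-3-carboxylate (stereocentres as in 16)
Conditions: I2, Me3SiN3, pyridine, CH2Cl2, 0 → 23 °C
Reagents that add atoms: iodine, II
Why: α-Iodination of the β,β-disubstituted enone by conjugate addition of azide, iodination of the resulting silyl enol ether and elimination (addition–elimination α-halogenation of enones) should install the C1 handle without creating a stereocentre.

**Step 9**
Reactants: 17 iodo enone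
Product: 18 methyl 6,7-dihydroxy-5-iodo-4,7a-dimethyl-2,3,3a,6,7,7a-hexahydro-1H-indene-3-carboxylate (6,7-trans diol, 7-OH cis to the 7a-methyl)
Conditions: Me4NBH(OAc)3, MeCN–AcOH, −30 °C
Reagents that add atoms: none
Why: Hydroxyl-directed reduction (Evans–Saksena type) should deliver hydride from the boron bound to the C3 oxygen to the same face of the C2 ketone, which gives the trans-2,3-diol and sets C2.

**Step 10**
Reactants: 18 iodo diol; 19 (S)-citronellal
Product: 20 methyl 6,7-dihydroxy-5-[(1S,3S)-1-hydroxy-3,7-dimethyloct-6-en-1-yl]-4,7a-dimethyl-2,3,3a,6,7,7a-hexahydro-1H-indene-3-carboxylate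
Conditions: 19 (1.5 equiv), CrCl2 (6 equiv), NiCl2 (2 mol%), DMSO, 23 °C
Reagents that add atoms: none
Why: The Nozaki–Hiyama–Kishi coupling tolerates the ester and free hydroxyls, and A(1,3) strain with the C15 methyl should hold the aldehyde hydrogen in the alkene plane and its chain on the face away from the C2 hydroxyl, giving the 2,14-anti carbinol of the target; C12 comes from 19.

**Step 11**
Reactants: 20 triol
Product: 21 tris(triethylsilyl) ether of 20
Conditions: TESOTf, 2,6-lutidine, CH2Cl2, −40 → 0 °C
Reagents that add atoms: triethylsilyl triflate, CC[Si](CC)(CC)OS(=O)(=O)C(F)(F)F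
Why: Silyl triflate silylation should protect all three hydroxyls, the hindered C3 one included, for the organometallic steps that follow.

**Step 12**
Reactants: 21 tris-silyl ether ester
Product: 22 methyl ketone (the CO2Me of 21 replaced by COCH3)
Conditions: Me3SiCH2Li, THF–pentane, −20 → 0 °C; then AcOH–MeOH
Reagents that add atoms: (trimethylsilyl)methyllithium, C[Si](C)(C)C[Li]
Why: Addition–elimination gives an α-silyl ketone that is deprotonated at the silyl-bearing carbon (so no second addition and no enolisation toward C7) and protodesilylation on work-up gives the methyl ketone in one pot.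

**Step 13**
Reactants: 22 methyl ketone
Product: 23 enol triflate (C8(OTf)=C19H2)
Conditions: KN(SiMe3)2, THF, −78 °C; PhNTf2, −78 → −20 °C
Reagents that add atoms: N-phenylbis(trifluoromethanesulfonimide), O=S(=O)(N(c1ccccc1)S(=O)(=O)C(F)(F)F)C(F)(F)F
Why: Kinetic deprotonation of the methyl ketone at the methyl group by the bulky amide and O-triflation should give the 1,1-disubstituted enol triflate without epimerising C7.

**Step 14**
Reactants: 23 enol triflate
Product: 24 aldehyde (isopropylidene terminus of 23 cleaved to C9 aldehyde)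
Conditions: OsO4 (2 mol%), NaIO4, 2,6-lutidine, dioxane–H2O, 23 °C
Reagents that add atoms: sodium periodate, [Na+].[O-]I(=O)(=O)=O
Why: Johnson–Lemieux cleavage should select the unhindered trisubstituted alkene over the shielded tetrasubstituted C1=C15 bond and the electron-poor enol triflate.

**Step 15**
Reactants: 24 aldehyde enol triflate
Product: 25 9-hydroxy-2,3,14-tris(triethylsilyloxy)trinervita-1(15),8(19)-diene
Conditions: CrCl2 (10 equiv), NiCl2 (5 mol%), DMF, 23 °C, 2 mM, syringe-pump addition
Reagents that add atoms: none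
Why: Intramolecular Nozaki–Hiyama–Kishi reaction (nickel-catalysed activation of the enol triflate, transfer to chromium, addition to the aldehyde) under high dilution should close ring C and create the C8(19) methylene and C9 carbinol together, the C9 configuration arising from macrocyclic control in the ring-closing conformer.

**Step 16**
Reactants: 25 macrocyclic tris-silyl ether
Product: 26 trinervita-1(15),8(19)-diene-2,3,9,14-tetrol (configuration of the target)
Conditions: HF·pyridine, THF–pyridine, 0 → 23 °C
Reagents that add atoms: none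
Why: Buffered fluoride desilylation should remove the three triethylsilyl groups without allylic transposition.

**Step 17**
Reactants: 26 tetraol
Product: 27 target, 3-hydroxytrinervita-1(15),8(19)-diene-2,9,14-triyl triacetate
Conditions: Ac2O (3.3 equiv), pyridine, DMAP (5 mol%), CH2Cl2, −20 → 0 °C
Reagents that add atoms: acetic anhydride, CC(=O)OC(C)=O
Why: The three allylic secondary hydroxyls (C2, C9, C14) should acylate much faster than the C3 hydroxyl, which is neopentyl-like next to the quaternary C4, so controlled acetylation gives the triacetate with C3–OH free.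

**Compound list**

1 | (R)-4-(tert-butyldimethylsilyloxy)cyclopent-2-en-1-one | O=C1C=C[C@H](O[Si](C)(C)C(C)(C)C)C1 | starting material
2 | isopropenylmagnesium bromide | C=C(C)[Mg]Br | starting material
3 | (3S,4R)-4-(tert-butyldimethylsilyloxy)-3-(prop-1-en-2-yl)cyclopentan-1-one | C=C(C)[C@@H]1CC(=O)C[C@H]1O[Si](C)(C)C(C)(C)C | intermediate
4 | (R)-4-(prop-1-en-2-yl)cyclopent-2-en-1-one | C=C(C)[C@@H]1CC(=O)C=C1 | intermediate
5 | trans-3-methyl-4-(prop-1-en-2-yl)-1-(trimethylsilyloxy)cyclopent-1-ene | C=C(C)[C@@H]1CC(O[Si](C)(C)C)=C[C@H]1C | intermediate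
6 | (S)-3-methyl-4-(prop-1-en-2-yl)cyclopent-2-en-1-one | C=C(C)[C@@H]1CC(=O)C=C1C | intermediate
7 | phenyl vinyl sulfone | C=CS(=O)(=O)c1ccccc1 | starting material
8 | 2-(tert-butyldimethylsilyloxy)-4-methyl-5-(prop-1-en-2-yl)cyclopenta-1,3-diene (C5 configured as C4 of 6) | C=C(C)[C@@H]1C=C(O[Si](C)(C)C(C)(C)C)C=C1C | intermediate
9 | 2-(tert-butyldimethylsilyloxy)-4-methyl-5-endo-(phenylsulfonyl)-7-(prop-1-en-2-yl)bicyclo[2.2.1]hept-2-ene, isopropenyl syn to C2=C3 | C=C(C)[C@@H]1[C@H]2C[C@H](S(=O)(=O)c3ccccc3)[C@]1(C)C=C2O[Si](C)(C)C(C)(C)C | intermediate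
10 | (1R,4S,7S)-2-(tert-butyldimethylsilyloxy)-4-methyl-7-(prop-1-en-2-yl)bicyclo[2.2.1]hept-2-ene | C=C(C)[C@@H]1[C@H]2CC[C@]1(C)C=C2O[Si](C)(C)C(C)(C)C | intermediate
11 | (1R,2R,3S)-2-acetyl-3-formyl-3-methylcyclopentane-1-carboxylic acid | CC(=O)[C@@H]1[C@H](C(=O)O)CC[C@]1(C)C=O | intermediate
12 | methyl (1R,2R,3S)-2-acetyl-3-formyl-3-methylcyclopentane-1-carboxylate | CC(=O)[C@@H]1[C@H](C(=O)OC)CC[C@]1(C)C=O | intermediate
13 | ethyl vinyl ether | C=COCC | starting material
14 | methyl (1R,2R,3S)-2-acetyl-3-[(1R)-2-ethoxy-1-(trimethylsilyloxy)prop-2-en-1-yl]-3-methylcyclopentane-1-carboxylate | CC(=O)[C@@H]1[C@H](C(=O)OC)CC[C@]1(C)[C@@H](O[Si](C)(C)C)C(=C)OCC | intermediate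
15 | methyl 4,7-dihydroxy-4,7a-dimethyl-6-oxooctahydro-1H-indene-3-carboxylate (cis-fused, other centres as in 16, C4 epimers) | C1C(C)(O)[C@@H]2[C@H](C(=O)OC)CC[C@]2(C)[C@@H](O)C1=O | intermediate
16 | methyl (3R,3aS,7R,7aS)-7-hydroxy-4,7a-dimethyl-6-oxo-2,3,3a,6,7,7a-hexahydro-1H-indene-3-carboxylate | C1=C(C)[C@@H]2[C@H](C(=O)OC)CC[C@]2(C)[C@@H](O)C1=O | intermediate
17 | methyl 7-hydroxy-5-iodo-4,7a-dimethyl-6-oxo-2,3,3a,6,7,7a-hexahydro-1H-indene-3-carboxylate (stereocentres as in 16) | IC1=C(C)[C@@H]2[C@H](C(=O)OC)CC[C@]2(C)[C@@H](O)C1=O | intermediate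
18 | methyl 6,7-dihydroxy-5-iodo-4,7a-dimethyl-2,3,3a,6,7,7a-hexahydro-1H-indene-3-carboxylate (6,7-trans diol, 7-OH cis to 7a-methyl) | IC1=C(C)[C@@H]2[C@H](C(=O)OC)CC[C@]2(C)[C@@H](O)[C@@H]1O | intermediate
19 | (S)-citronellal, (3S)-3,7-dimethyloct-6-enal | CC(C)=CCC[C@H](C)CC=O | starting material
20 | methyl 6,7-dihydroxy-5-[(1S,3S)-1-hydroxy-3,7-dimethyloct-6-en-1-yl]-4,7a-dimethyl-2,3,3a,6,7,7a-hexahydro-1H-indene-3-carboxylate (ring centres as in 18) | CC(C)=CCC[C@H](C)C[C@H](O)C1=C(C)[C@@H]2[C@H](C(=O)OC)CC[C@]2(C)[C@@H](O)[C@@H]1O | intermediate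
21 | tris(triethylsilyl) ether of 20 | CC(C)=CCC[C@H](C)C[C@H](O[Si](CC)(CC)CC)C1=C(C)[C@@H]2[C@H](C(=O)OC)CC[C@]2(C)[C@@H](O[Si](CC)(CC)CC)[C@@H]1O[Si](CC)(CC)CC | intermediate
22 | methyl ketone corresponding to 21 (3-acetyl in place of 3-methoxycarbonyl) | CC(C)=CCC[C@H](C)C[C@H](O[Si](CC)(CC)CC)C1=C(C)[C@@H]2[C@H](C(C)=O)CC[C@]2(C)[C@@H](O[Si](CC)(CC)CC)[C@@H]1O[Si](CC)(CC)CC | intermediate
23 | enol triflate of 22 (1-substituted vinyl trifluoromethanesulfonate) | CC(C)=CCC[C@H](C)C[C@H](O[Si](CC)(CC)CC)C1=C(C)[C@@H]2[C@H](C(=C)OS(=O)(=O)C(F)(F)F)CC[C@]2(C)[C@@H](O[Si](CC)(CC)CC)[C@@H]1O[Si](CC)(CC)CC | intermediate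
24 | aldehyde from cleavage of the isopropylidene group of 23 (open-chain precursor of ring C) | O=CCC[C@H](C)C[C@H](O[Si](CC)(CC)CC)C1=C(C)[C@@H]2[C@H](C(=C)OS(=O)(=O)C(F)(F)F)CC[C@]2(C)[C@@H](O[Si](CC)(CC)CC)[C@@H]1O[Si](CC)(CC)CC | intermediate
25 | 9-hydroxy-2,3,14-tris(triethylsilyloxy)trinervita-1(15),8(19)-diene (configuration of the target) | C=C1[C@H](O)CC[C@H](C)C[C@H](O[Si](CC)(CC)CC)C2=C(C)[C@@H]3[C@H]1CC[C@]3(C)[C@@H](O[Si](CC)(CC)CC)[C@@H]2O[Si](CC)(CC)CC | intermediate
26 | trinervita-1(15),8(19)-diene-2,3,9,14-tetrol (configuration of the target) | C=C1[C@H](O)CC[C@H](C)C[C@H](O)C2=C(C)[C@@H]3[C@H]1CC[C@]3(C)[C@@H](O)[C@@H]2O | intermediate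
27 | 3-hydroxytrinervita-1(15),8(19)-diene-2,9,14-triyl triacetate (CNP0318778.1) | C=C1[C@H](OC(C)=O)CC[C@H](C)C[C@H](OC(C)=O)C2=C(C)[C@@H]3[C@H]1CC[C@]3(C)[C@@H](O)[C@@H]2OC(C)=O | target

**Totals and risks**

Total step count: 17. Longest linear sequence: 17 steps (1 to 27).

Step 3. The [1,5]-hydrogen shift or dimerisation of the 5-substituted diene may outrun the cycloaddition, or attack syn to the isopropenyl group may compete. Fallback: the neutral diene is avoided. Setting out from 6, the kinetic lithium dienolate (LiN(iPr)2, THF, −78 °C) is treated with 7; conjugate addition at C7 anti to the C16 substituent and closure of the α-sulfonyl carbanion onto the enone β-carbon C4 (anionic double Michael addition) give the bicyclic keto sulfone F1. Because the other α-carbon of F1 is a bridgehead, enolisation is possible only toward C3, and O-silylation (LiN(iPr)2, TBSOTf, THF, −78 °C) comes back to the route at 9.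

Step 7. The enol ether may simply hydrolyse to the methyl ketone before the C–C bond forms (which would lose the distinction between the two methyl ketones), or the silyl ether may lactonise onto the ester. Fallback: the C1 enolate is made reductively. Setting out from 14, N-bromosuccinimide in wet THF with NaHCO3 at 0 °C gives the bromomethyl ketone F2. SmI2 (THF, −78 °C) then forms the samarium enolate at C1 only, which adds to the C15 ketone (intramolecular Reformatsky-type aldol) to give the silylated tertiary aldol F3. Treatment with 1 M HCl in THF dehydrates and desilylates it and comes back to the route at 16.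

Step 15. Ring closure may show poor facial selectivity (or the wrong sense) at C9. Fallback: the ring closure is kept but C9 is set by reagent control. Setting out from 24, the cyclisation mixture containing the C9 epimer F4 is oxidised with 1,1,1-triacetoxy-1,1-dihydro-1,2-benziodoxol-3(1H)-one (NaHCO3, CH2Cl2) to the macrocyclic α-methylene ketone F5. Enantioselective reduction with catecholborane and (S)-1-methyl-3,3-diphenyltetrahydro-1H,3H-pyrrolo[1,2-c][1,3,2]oxazaborole (PhMe, −78 °C), the alkenyl group acting as the large substituent, comes back to the route at 25.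

**Further compounds**

F1 | step 3 | 4-methyl-5-(phenylsulfonyl)-7-(prop-1-en-2-yl)bicyclo[2.2.1]heptan-2-one (isopropenyl syn to the C2–C3 bridge, sulfone epimers) | C=C(C)[C@@H]1[C@H]2CC(S(=O)(=O)c3ccccc3)[C@]1(C)CC2=O
F2 | step 7 | methyl (1R,2R,3S)-2-acetyl-3-[(1R)-3-bromo-2-oxo-1-(trimethylsilyloxy)propyl]-3-methylcyclopentane-1-carboxylate | CC(=O)[C@@H]1[C@H](C(=O)OC)CC[C@]1(C)[C@@H](O[Si](C)(C)C)C(=O)CBr
F3 | step 7 | 7-O-trimethylsilyl ether of 15 (C4 epimers) | C1C(C)(O)[C@@H]2[C@H](C(=O)OC)CC[C@]2(C)[C@@H](O[Si](C)(C)C)C1=O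
F4 | step 15 | C9 epimer of 25 | C=C1[C@@H](O)CC[C@H](C)C[C@H](O[Si](CC)(CC)CC)C2=C(C)[C@@H]3[C@H]1CC[C@]3(C)[C@@H](O[Si](CC)(CC)CC)[C@@H]2O[Si](CC)(CC)CC
F5 | step 15 | 2,3,14-tris(triethylsilyloxy)trinervita-1(15),8(19)-dien-9-one | C=C1C(=O)CC[C@H](C)C[C@H](O[Si](CC)(CC)CC)C2=C(C)[C@@H]3[C@H]1CC[C@]3(C)[C@@H](O[Si](CC)(CC)CC)[C@@H]2O[Si](CC)(CC)CC
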